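Ring A of unit 2 (the 8''-linked flavone; unit 1 is the 3-linked one) is cut back to an alkyne on C3 of unit 1 and the four carbons of 3-ethoxycyclobutenone. The feature used is that C8'' lies between two oxygen-bearing carbons, C7'' and C8a'', of a phloroglucinol ring whose third oxygen sits on C5''. One thermal benzannulation forms C8''–C8a'', C6''–C7'' and C4a''–C8a'' and delivers the three oxygens differentiated as free OH (future O1''), OTIPS and OEt, so the pyranone of unit 2 can grow only at O1''/C4a''. The precursor is tri-O-methylapigenin carrying a TIPSO–C≡C group on C3.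

Key step: step 7

Assumption: the target is drawn without an axial descriptor, so the C3–C8'' axis is treated as configurationally unassigned and no atroposelection is planned.

Remark: the bulky triisopropylsilyl group is kept on the ynol oxygen and all other oxygens are methyl ethers. These pass every step unchanged and fall together with the ethyl ether in the last step.

Step 1
Reactants: 1 2,4,6-trimethoxybenzaldehyde; 2 4-ethynylanisole
Product: 4 rac-3-(4-methoxyphenyl)-1-(2,4,6-trimethoxyphenyl)prop-2-yn-1-ol, via lithium (4-methoxyphenyl)acetylide 3 (not isolated)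
Conditions: 2, n-BuLi, THF, −78 °C; then 1, −78 → 0 °C; H2O
Reagents that add atoms: none
Why: 1,2-addition of a lithium acetylide to a non-enolisable aryl aldehyde; the carbinol centre forms as a racemate, which does not matter because step 2 oxidises it away.

Step 2
Reactants: 4 rac-3-(4-methoxyphenyl)-1-(2,4,6-trimethoxyphenyl)prop-2-yn-1-ol (used crude)
Product: 5 3-(4-methoxyphenyl)-1-(2,4,6-trimethoxyphenyl)prop-2-yn-1-one
Conditions: activated MnO2, CH2Cl2, rt
Reagents that add atoms: none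
Why: MnO2 oxidation of a benzylic, propargylic alcohol under neutral conditions, which spares the acid-labile electron-rich carbinol and the alkyne.

Step 3
Reactants: 5 3-(4-methoxyphenyl)-1-(2,4,6-trimethoxyphenyl)prop-2-yn-1-one
Product: 6 3-iodo-5,7-dimethoxy-2-(4-methoxyphenyl)-4H-chromen-4-one
Conditions: ICl (1.1 equiv), CH2Cl2, −78 °C
Reagents that add atoms: iodine monochloride, ClI
Why: electrophilic iodocyclisation of an ortho-methoxyaryl ynone (6-endo-dig attack of the methoxy oxygen on the iodonium-activated alkyne, then demethylation of the oxonium by chloride), run cold with near-stoichiometric ICl so that the activated C6 and C8 positions are not iodinated.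

Step 4
Reactants: 6 3-iodo-5,7-dimethoxy-2-(4-methoxyphenyl)-4H-chromen-4-one; 7 ethynyltrimethylsilane
Product: 8 5,7-dimethoxy-2-(4-methoxyphenyl)-3-[(trimethylsilyl)ethynyl]-4H-chromen-4-one
Conditions: PdCl2(PPh3)2 (cat.), CuI (cat.), Et3N, THF, 50 °C
Reagents that add atoms: none
Why: Sonogashira coupling; the C3–I bond is that of an α-iodoenone and should undergo oxidative addition readily, while the silyl cap prevents double coupling.

Step 5
Reactants: 8 5,7-dimethoxy-2-(4-methoxyphenyl)-3-[(trimethylsilyl)ethynyl]-4H-chromen-4-one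
Product: 9 3-ethynyl-5,7-dimethoxy-2-(4-methoxyphenyl)-4H-chromen-4-one
Conditions: K2CO3 (cat.), MeOH/CH2Cl2, rt
Reagents that add atoms: none
Why: methoxide-catalysed protodesilylation of an alkynylsilane; the 2-aryl group shields C2 of the pyranone from methoxide at room temperature.

Step 6
Reactants: 9 3-ethynyl-5,7-dimethoxy-2-(4-methoxyphenyl)-4H-chromen-4-one
Product: 12 5,7-dimethoxy-2-(4-methoxyphenyl)-3-{[tri(propan-2-yl)silyloxy]ethynyl}-4H-chromen-4-one, via lithium acetylide 10 (not isolated), via lithium ynolate 11 (not isolated)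
Conditions: LiN(SiMe3)2, THF, −78 °C; t-BuOOLi (from t-BuOOH and LiN(SiMe3)2), −78 → 0 °C; i-Pr3SiOTf, −78 → 0 °C
Reagents that add atoms: tert-butyl hydroperoxide, CC(C)(C)OO; tri(propan-2-yl)silyl trifluoromethanesulfonate, CC(C)[Si](OS(=O)(=O)C(F)(F)F)(C(C)C)C(C)C
Why: oxidation of a lithium acetylide by lithium tert-butyl peroxide to the ynolate followed by O-silylation with a bulky silyl triflate, the standard entry to triisopropylsiloxyalkynes from terminal alkynes; the amide base, unlike an alkyllithium, should leave the C4 carbonyl alone, and the flavone has no other acidic C–H because C3 is substituted.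

Step 7
Reactants: 12 5,7-dimethoxy-2-(4-methoxyphenyl)-3-{[tri(propan-2-yl)silyloxy]ethynyl}-4H-chromen-4-one; 13 3-ethoxycyclobut-2-en-1-one
Product: 17 3-{4-ethoxy-2-hydroxy-6-[tri(propan-2-yl)silyloxy]phenyl}-5,7-dimethoxy-2-(4-methoxyphenyl)-4H-chromen-4-one, via vinylketene 14 (not isolated), via vinylcyclobutenone 15 (not isolated), via dienylketene 16 (not isolated)
Conditions: 13 (2 equiv), toluene, 80 → 110 °C, sealed tube
Reagents that add atoms: none
Why: Proposed new method: on heating, 13 undergoes four-electron electrocyclic opening to vinylketene 14, the flavone-bearing alkyne carbon of 12 (β to the siloxy oxygen) adds to the ketene carbonyl carbon in a [2+2] cycloaddition to give 15, and 15 reopens to dienylketene 16, which closes ring A of unit 2 by six-electron electrocyclisation (the C4a''–C8a'' bond) and enolises to the phenol. The closest known reaction type is the Danheiser benzannulation of cyclobutenones with triisopropylsiloxyalkynes to resorcinol monosilyl ethers; untested are the 3-alkoxy group on the cyclobutenone and the hindered, electron-poor chromon-3-yl group on the alkyne. The one ring formed is closed in pericyclic fashion, two bonds (C8''–C8a'', C6''–C7'') by the [2+2] step and the third by the 6π closure. No stereocentre is created. The selectivity required is regiochemical and is secured by the siloxy group, which polarises the alkyne so that its β-carbon bonds to the ketene carbon; this places the flavone between the new hydroxyl (C8a'') and the siloxy carbon (C7''), with the ethoxy carbon (C5'') para to it. The bulky silyl group suppresses silyl transfer and excess 13 offsets loss of 14 to dimerisation.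

Step 8
Reactants: 17 3-{4-ethoxy-2-hydroxy-6-[tri(propan-2-yl)silyloxy]phenyl}-5,7-dimethoxy-2-(4-methoxyphenyl)-4H-chromen-4-one; 18 ethyl 3-(4-methoxyphenyl)prop-2-ynoate
Product: 19 ethyl (2Z)-3-{5-ethoxy-2-[5,7-dimethoxy-2-(4-methoxyphenyl)-4-oxo-4H-chromen-3-yl]-3-[tri(propan-2-yl)silyloxy]phenoxy}-3-(4-methoxyphenyl)prop-2-enoate
Conditions: K2CO3, DMF, 70 °C
Reagents that add atoms: none
Why: base-mediated oxa-Michael addition of the single free phenol to an arylpropiolate (first stage of the Ruhemann flavone synthesis); anti addition should favour the Z enol ether, and any E isomer can be carried on because the acid of step 10 equilibrates the geometry.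

Step 9
Reactants: 19 ethyl (2Z)-3-{5-ethoxy-2-[5,7-dimethoxy-2-(4-methoxyphenyl)-4-oxo-4H-chromen-3-yl]-3-[tri(propan-2-yl)silyloxy]phenoxy}-3-(4-methoxyphenyl)prop-2-enoate
Product: 21 (2Z)-3-{5-ethoxy-3-hydroxy-2-[5,7-dimethoxy-2-(4-methoxyphenyl)-4-oxo-4H-chromen-3-yl]phenoxy}-3-(4-methoxyphenyl)prop-2-enoic acid, via desilylated ester 20 (not isolated)
Conditions: n-Bu4NF, THF, 0 °C; then LiOH, MeOH/H2O, 40 °C; aq. HCl to pH 3
Reagents that add atoms: lithium hydroxide, [Li+].[OH-]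
Why: fluoride cleavage of the aryl silyl ether and ester saponification in one flask; the silyl group is no longer needed once the ether oxygen is fixed, and the 3-substituted flavone and the aryl vinyl ether should tolerate mild hydroxide.

Step 10
Reactants: 21 (2Z)-3-{5-ethoxy-3-hydroxy-2-[5,7-dimethoxy-2-(4-methoxyphenyl)-4-oxo-4H-chromen-3-yl]phenoxy}-3-(4-methoxyphenyl)prop-2-enoic acid
Product: 22 3-[5-ethoxy-7-hydroxy-2-(4-methoxyphenyl)-4-oxo-4H-chromen-8-yl]-5,7-dimethoxy-2-(4-methoxyphenyl)-4H-chromen-4-one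
Conditions: Eaton's reagent (P2O5 in MeSO3H), rt → 40 °C
Reagents that add atoms: none
Why: intramolecular Friedel–Crafts acylation of a 3-aryloxycinnamic acid (second stage of the Ruhemann flavone synthesis), which can close the six-membered pyranone only at C4a'', the one free carbon ortho to the ether oxygen and activated by the ortho ethoxy and para hydroxy groups.

Step 11
Reactants: 22 3-[5-ethoxy-7-hydroxy-2-(4-methoxyphenyl)-4-oxo-4H-chromen-8-yl]-5,7-dimethoxy-2-(4-methoxyphenyl)-4H-chromen-4-one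
Product: 23 3,8''-biapigenin
Conditions: BBr3 (excess), CH2Cl2, −78 °C → rt; then H2O
Reagents that add atoms: none
Why: Lewis-acid cleavage of aryl alkyl ethers, the peri ethers (5-OMe, 5''-OEt) going first through chelation to the C4 carbonyls; anhydrous conditions at or below room temperature should avoid the hydrolytic ring opening and reclosure (Wessely–Moser rearrangement) that would move the linkage from C8'' to C6''.

Compound list
1 | 2,4,6-trimethoxybenzaldehyde | COc1cc(OC)c(C=O)c(OC)c1 | starting material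
2 | 4-ethynylanisole | C#Cc1ccc(OC)cc1 | starting material
3 | lithium (4-methoxyphenyl)acetylide | [Li]C#Cc1ccc(OC)cc1 | intermediate (not isolated)
4 | rac-3-(4-methoxyphenyl)-1-(2,4,6-trimethoxyphenyl)prop-2-yn-1-ol | COc1ccc(C#CC(O)c2c(OC)cc(OC)cc2OC)cc1 | intermediate
5 | 3-(4-methoxyphenyl)-1-(2,4,6-trimethoxyphenyl)prop-2-yn-1-one | COc1ccc(C#CC(=O)c2c(OC)cc(OC)cc2OC)cc1 | intermediate
6 | 3-iodo-5,7-dimethoxy-2-(4-methoxyphenyl)-4H-chromen-4-one | O=c1c(I)c(-c2ccc(OC)cc2)oc2cc(OC)cc(OC)c12 | intermediate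
7 | ethynyltrimethylsilane | C#C[Si](C)(C)C | starting material
8 | 5,7-dimethoxy-2-(4-methoxyphenyl)-3-[(trimethylsilyl)ethynyl]-4H-chromen-4-one | O=c1c(C#C[Si](C)(C)C)c(-c2ccc(OC)cc2)oc2cc(OC)cc(OC)c12 | intermediate
9 | 3-ethynyl-5,7-dimethoxy-2-(4-methoxyphenyl)-4H-chromen-4-one | C#Cc1c(-c2ccc(OC)cc2)oc2cc(OC)cc(OC)c2c1=O | intermediate
10 | {[5,7-dimethoxy-2-(4-methoxyphenyl)-4-oxo-4H-chromen-3-yl]ethynyl}lithium | [Li]C#Cc1c(-c2ccc(OC)cc2)oc2cc(OC)cc(OC)c2c1=O | intermediate (not isolated)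
11 | lithium 2-[5,7-dimethoxy-2-(4-methoxyphenyl)-4-oxo-4H-chromen-3-yl]ethyn-1-olate | [Li+].[O-]C#Cc1c(-c2ccc(OC)cc2)oc2cc(OC)cc(OC)c2c1=O | intermediate (not isolated)
12 | 5,7-dimethoxy-2-(4-methoxyphenyl)-3-{[tri(propan-2-yl)silyloxy]ethynyl}-4H-chromen-4-one | O=c1c(C#CO[Si](C(C)C)(C(C)C)C(C)C)c(-c2ccc(OC)cc2)oc2cc(OC)cc(OC)c12 | intermediate (key-step precursor)
13 | 3-ethoxycyclobut-2-en-1-one | CCOC1=CC(=O)C1 | starting material
14 | 3-ethoxybuta-1,3-dien-1-one | CCOC(=C)C=C=O | intermediate (not isolated)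
15 | rac-4-(1-ethoxyethenyl)-2-[5,7-dimethoxy-2-(4-methoxyphenyl)-4-oxo-4H-chromen-3-yl]-3-[tri(propan-2-yl)silyloxy]cyclobut-2-en-1-one | CCOC(=C)C1C(=O)C(c2c(-c3ccc(OC)cc3)oc3cc(OC)cc(OC)c3c2=O)=C1O[Si](C(C)C)(C(C)C)C(C)C | intermediate (not isolated)
16 | (3E)-5-ethoxy-2-[5,7-dimethoxy-2-(4-methoxyphenyl)-4-oxo-4H-chromen-3-yl]-3-[tri(propan-2-yl)silyloxy]hexa-1,3,5-trien-1-one (ketene carbon and ethoxyvinyl group cis) | CCOC(=C)/C=C(O[Si](C(C)C)(C(C)C)C(C)C)\C(=C=O)c1c(-c2ccc(OC)cc2)oc2cc(OC)cc(OC)c2c1=O | intermediate (not isolated)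
17 | 3-{4-ethoxy-2-hydroxy-6-[tri(propan-2-yl)silyloxy]phenyl}-5,7-dimethoxy-2-(4-methoxyphenyl)-4H-chromen-4-one | O=c1c(-c2c(O)cc(OCC)cc2O[Si](C(C)C)(C(C)C)C(C)C)c(-c2ccc(OC)cc2)oc2cc(OC)cc(OC)c12 | intermediate (key-step product)
18 | ethyl 3-(4-methoxyphenyl)prop-2-ynoate | CCOC(=O)C#Cc1ccc(OC)cc1 | starting material
19 | ethyl (2Z)-3-{5-ethoxy-2-[5,7-dimethoxy-2-(4-methoxyphenyl)-4-oxo-4H-chromen-3-yl]-3-[tri(propan-2-yl)silyloxy]phenoxy}-3-(4-methoxyphenyl)prop-2-enoate | CCOC(=O)/C=C(\Oc1cc(OCC)cc(O[Si](C(C)C)(C(C)C)C(C)C)c1-c1c(-c2ccc(OC)cc2)oc2cc(OC)cc(OC)c2c1=O)c1ccc(OC)cc1 | intermediate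
20 | ethyl (2Z)-3-{5-ethoxy-3-hydroxy-2-[5,7-dimethoxy-2-(4-methoxyphenyl)-4-oxo-4H-chromen-3-yl]phenoxy}-3-(4-methoxyphenyl)prop-2-enoate | CCOC(=O)/C=C(\Oc1cc(OCC)cc(O)c1-c1c(-c2ccc(OC)cc2)oc2cc(OC)cc(OC)c2c1=O)c1ccc(OC)cc1 | intermediate (not isolated)
21 | (2Z)-3-{5-ethoxy-3-hydroxy-2-[5,7-dimethoxy-2-(4-methoxyphenyl)-4-oxo-4H-chromen-3-yl]phenoxy}-3-(4-methoxyphenyl)prop-2-enoic acid | OC(=O)/C=C(\Oc1cc(OCC)cc(O)c1-c1c(-c2ccc(OC)cc2)oc2cc(OC)cc(OC)c2c1=O)c1ccc(OC)cc1 | intermediate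
22 | 3-[5-ethoxy-7-hydroxy-2-(4-methoxyphenyl)-4-oxo-4H-chromen-8-yl]-5,7-dimethoxy-2-(4-methoxyphenyl)-4H-chromen-4-one | O=c1c(-c2c(O)cc(OCC)c3c(=O)cc(-c4ccc(OC)cc4)oc23)c(-c2ccc(OC)cc2)oc2cc(OC)cc(OC)c12 | intermediate
23 | 3,8''-biapigenin | O=c1c(-c2c(O)cc(O)c3c(=O)cc(-c4ccc(O)cc4)oc23)c(-c2ccc(O)cc2)oc2cc(O)cc(O)c12 | target

Total step count: 11. Longest linear sequence: 11 steps (from 1 and 2 to 23).

Steps most likely to fail

Step 7 (proposed new method). The hindered, electron-poor siloxyalkyne may capture the vinylketene too slowly, so that ketene dimerisation or a thermal silyl shift of 12 to a silylketene takes over. The alkoxy-stabilised cyclobutenone may also open only at temperatures the siloxyalkyne does not tolerate. The fallback uses known chemistry, sets out from 6 and rejoins the route at 23. Purchased 5,7-dimethoxy-2-(4-methoxyphenyl)-4H-chromen-4-one F1 would be iodinated at its most nucleophilic ring carbon, C8 (I2, CF3CO2Ag, CH2Cl2), to 8-iodo-5,7-dimethoxy-2-(4-methoxyphenyl)-4H-chromen-4-one F2. Miyaura borylation (B2pin2, PdCl2(dppf), KOAc, dioxane, 90 °C) would give 5,7-dimethoxy-2-(4-methoxyphenyl)-8-(4,4,5,5-tetramethyl-1,3,2-dioxaborolan-2-yl)-4H-chromen-4-one F3. Suzuki–Miyaura coupling of F3 with 6 (Pd(OAc)2, SPhos, K3PO4, toluene/H2O, 100 °C) would give 3-[5,7-dimethoxy-2-(4-methoxyphenyl)-4-oxo-4H-chromen-8-yl]-5,7-dimethoxy-2-(4-methoxyphenyl)-4H-chromen-4-one F4, and BBr3 as in step 11 would give 23.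

Step 6. The acetylide or ynolate may add to the C4 carbonyl of a second molecule, oxygen transfer may stay incomplete, silylation may go to carbon, or the siloxyalkyne may hydrolyse on silica. The fallback avoids ynolate chemistry by installing an alkoxyalkyne through cross-coupling; it sets out from 6 and rejoins the route at 23. Negishi coupling of 6 with chloro(ethoxyethynyl)zinc F5 (from ethoxyacetylene, n-BuLi and ZnCl2; Pd(PPh3)4, THF, rt) would give 3-(ethoxyethynyl)-5,7-dimethoxy-2-(4-methoxyphenyl)-4H-chromen-4-one F6. Heating F6 with 13 in benzene at 80 °C (the alkoxyalkyne form of the same benzannulation) would give 3-(2,4-diethoxy-6-hydroxyphenyl)-5,7-dimethoxy-2-(4-methoxyphenyl)-4H-chromen-4-one F7. Addition to 18 as in step 8 would give ethyl (2Z)-3-{3,5-diethoxy-2-[5,7-dimethoxy-2-(4-methoxyphenyl)-4-oxo-4H-chromen-3-yl]phenoxy}-3-(4-methoxyphenyl)prop-2-enoate F8. Saponification with LiOH would give (2Z)-3-{3,5-diethoxy-2-[5,7-dimethoxy-2-(4-methoxyphenyl)-4-oxo-4H-chromen-3-yl]phenoxy}-3-(4-methoxyphenyl)prop-2-enoic acid F9. Eaton's reagent would close it to 3-[5,7-diethoxy-2-(4-methoxyphenyl)-4-oxo-4H-chromen-8-yl]-5,7-dimethoxy-2-(4-methoxyphenyl)-4H-chromen-4-one F10, and BBr3 as in step 11 would give 23.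

Step 8. Conjugate addition of the ortho-hindered phenoxide to a deactivated β-aryl alkynoate may be slow. Prolonged heating with base may cause loss of the silyl group followed by double addition, or attack of the phenoxide on C2 of unit 1. The fallback forms the C4a''–C4'' bond first and the O1''–C2'' bond last; it sets out from 17 and rejoins the route at 22. Desilylation (n-Bu4NF, THF) would give 3-(4-ethoxy-2,6-dihydroxyphenyl)-5,7-dimethoxy-2-(4-methoxyphenyl)-4H-chromen-4-one F11, whose new ring is symmetric, so its two free carbons are equivalent. Friedel–Crafts acetylation (AcOH, BF3·OEt2, 80 °C) would give 3-(3-acetyl-4-ethoxy-2,6-dihydroxyphenyl)-5,7-dimethoxy-2-(4-methoxyphenyl)-4H-chromen-4-one F12. Claisen–Schmidt condensation with 4-methoxybenzaldehyde (KOH, EtOH, rt) would give 3-{4-ethoxy-2,6-dihydroxy-3-[(2E)-3-(4-methoxyphenyl)prop-2-enoyl]phenyl}-5,7-dimethoxy-2-(4-methoxyphenyl)-4H-chromen-4-one F13. Oxidative cyclisation (I2 cat., DMSO, 120 °C) through the only hydroxyl ortho to the enone would give 22.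

Further compounds
F1 | step 7 | 5,7-dimethoxy-2-(4-methoxyphenyl)-4H-chromen-4-one (purchased) | O=c1cc(-c2ccc(OC)cc2)oc2cc(OC)cc(OC)c12
F2 | step 7 | 8-iodo-5,7-dimethoxy-2-(4-methoxyphenyl)-4H-chromen-4-one | O=c1cc(-c2ccc(OC)cc2)oc2c(I)c(OC)cc(OC)c12
F3 | step 7 | 5,7-dimethoxy-2-(4-methoxyphenyl)-8-(4,4,5,5-tetramethyl-1,3,2-dioxaborolan-2-yl)-4H-chromen-4-one | O=c1cc(-c2ccc(OC)cc2)oc2c(B3OC(C)(C)C(C)(C)O3)c(OC)cc(OC)c12
F4 | step 7 | 3-[5,7-dimethoxy-2-(4-methoxyphenyl)-4-oxo-4H-chromen-8-yl]-5,7-dimethoxy-2-(4-methoxyphenyl)-4H-chromen-4-one | O=c1c(-c2c(OC)cc(OC)c3c(=O)cc(-c4ccc(OC)cc4)oc23)c(-c2ccc(OC)cc2)oc2cc(OC)cc(OC)c12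
F5 | step 6 | chloro(ethoxyethynyl)zinc | CCOC#C[Zn]Cl
F6 | step 6 | 3-(ethoxyethynyl)-5,7-dimethoxy-2-(4-methoxyphenyl)-4H-chromen-4-one | O=c1c(C#COCC)c(-c2ccc(OC)cc2)oc2cc(OC)cc(OC)c12
F7 | step 6 | 3-(2,4-diethoxy-6-hydroxyphenyl)-5,7-dimethoxy-2-(4-methoxyphenyl)-4H-chromen-4-one | O=c1c(-c2c(O)cc(OCC)cc2OCC)c(-c2ccc(OC)cc2)oc2cc(OC)cc(OC)c12
F8 | step 6 | ethyl (2Z)-3-{3,5-diethoxy-2-[5,7-dimethoxy-2-(4-methoxyphenyl)-4-oxo-4H-chromen-3-yl]phenoxy}-3-(4-methoxyphenyl)prop-2-enoate | CCOC(=O)/C=C(\Oc1cc(OCC)cc(OCC)c1-c1c(-c2ccc(OC)cc2)oc2cc(OC)cc(OC)c2c1=O)c1ccc(OC)cc1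
F9 | step 6 | (2Z)-3-{3,5-diethoxy-2-[5,7-dimethoxy-2-(4-methoxyphenyl)-4-oxo-4H-chromen-3-yl]phenoxy}-3-(4-methoxyphenyl)prop-2-enoic acid | OC(=O)/C=C(\Oc1cc(OCC)cc(OCC)c1-c1c(-c2ccc(OC)cc2)oc2cc(OC)cc(OC)c2c1=O)c1ccc(OC)cc1
F10 | step 6 | 3-[5,7-diethoxy-2-(4-methoxyphenyl)-4-oxo-4H-chromen-8-yl]-5,7-dimethoxy-2-(4-methoxyphenyl)-4H-chromen-4-one | O=c1c(-c2c(OCC)cc(OCC)c3c(=O)cc(-c4ccc(OC)cc4)oc23)c(-c2ccc(OC)cc2)oc2cc(OC)cc(OC)c12
F11 | step 8 | 3-(4-ethoxy-2,6-dihydroxyphenyl)-5,7-dimethoxy-2-(4-methoxyphenyl)-4H-chromen-4-one | O=c1c(-c2c(O)cc(OCC)cc2O)c(-c2ccc(OC)cc2)oc2cc(OC)cc(OC)c12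
F12 | step 8 | 3-(3-acetyl-4-ethoxy-2,6-dihydroxyphenyl)-5,7-dimethoxy-2-(4-methoxyphenyl)-4H-chromen-4-one | CC(=O)c1c(OCC)cc(O)c(-c2c(-c3ccc(OC)cc3)oc3cc(OC)cc(OC)c3c2=O)c1O
F13 | step 8 | 3-{4-ethoxy-2,6-dihydroxy-3-[(2E)-3-(4-methoxyphenyl)prop-2-enoyl]phenyl}-5,7-dimethoxy-2-(4-methoxyphenyl)-4H-chromen-4-one | COc1ccc(/C=C/C(=O)c2c(OCC)cc(O)c(-c3c(-c4ccc(OC)cc4)oc4cc(OC)cc(OC)c4c3=O)c2O)cc1
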